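**Plan**
- Retrosynthesis first cuts the ester between the side-chain oxygen of ring A and the carbonyl of the central 3-hydroxybutanoate, then the ArCH2–C(=O) bond of the ring B side chain, and last, in each benzoate ring, the bonds C1–C6 and C3–C4.
- The enabling feature: in ring A the atoms C1, C2, C3 and the ester carbon are an acetoacetate of the secondary alcohol, and C4, C5, C6 with the 2-oxypropyl chain are a 5-oxyhex-2-enoate. The 2,4-dioxygenated benzoate is therefore a 4-alkoxycarbonylcyclohexane-1,3-dione two hydrogens removed; ring B is the same pattern with a crotonate.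
- Forward, one acetoacetate (4) is annulated twice, with enoate 8 to close ring A and with methyl crotonate to close ring B. Each dione is dehydrogenated and benzylated, ring B is extended by lateral acylation and its silyl ether oxidized to the acid, the halves are esterified, and the last silyl ether is oxidized to the acid before hydrogenolysis.
- All four stereocentres are purchased: both benzoate-bearing carbinols from (R)-butane-1,3-diol, the ring A side chain from (R)-pent-4-en-2-ol, the ring B side chain from methyl (R)-3-hydroxybutanoate. No C–O bond at a stereocentre is broken anywhere.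

Key step: step 5

Remark on the chemistry: the cyclohexane-1,3-diones are drawn as triketo tautomers with undefined configuration at the two new ring carbons, and enolates or organolithium forms of numbered compounds carry no numbers of their own.

**Route**

Step 1
Reactants: 1 (R)-butane-1,3-diol
Product: 2 (R)-4-[(tert-butyldiphenylsilyl)oxy]butan-2-ol
Conditions: TBDPSCl (1.0 equiv), imidazole, CH2Cl2, 0 °C → rt
Reagents that add atoms: tert-butyl(chloro)diphenylsilane, CC(C)(C)[Si](Cl)(c1ccccc1)c1ccccc1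
Why: Silylation with a bulky chlorosilane should be strongly biased toward the primary hydroxyl of the 1,3-diol, and the secondary carbinol centre is not involved.

Step 2
Reactants: 2 (R)-4-[(tert-butyldiphenylsilyl)oxy]butan-2-ol; 3 diketene
Product: 4 (R)-4-[(tert-butyldiphenylsilyl)oxy]butan-2-yl 3-oxobutanoate
Conditions: diketene (1.2 equiv), DMAP (cat.), Et2O, 0 °C → rt
Reagents that add atoms: none
Why: Nucleophile-catalysed ring opening of diketene by an alcohol (acetoacetylation) acylates oxygen only, so the (R)-carbinol is retained.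

Step 3
Reactants: 5 (R)-pent-4-en-2-ol
Product: 6 (R)-tert-butyldimethyl(pent-4-en-2-yloxy)silane
Conditions: TBSCl, imidazole, DMF, rt
Reagents that add atoms: tert-butyl(chloro)dimethylsilane, CC(C)(C)[Si](C)(C)Cl
Why: Standard silylation of a secondary alcohol at oxygen, which leaves the stereocentre and the terminal alkene untouched.

Step 4
Reactants: 6 (R)-tert-butyldimethyl(pent-4-en-2-yloxy)silane; 7 methyl acrylate
Product: 8 methyl (R,E)-5-[(tert-butyldimethylsilyl)oxy]hex-2-enoate
Conditions: second-generation Grubbs catalyst RuCl2(=CHPh)(PCy3)(H2IMes) (3 mol%), methyl acrylate (3 equiv), CH2Cl2, 40 °C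
Reagents that add atoms: none
Why: Olefin cross-metathesis of a terminal alkene with an acrylate should favour the cross product as the E-enoate, because the acrylate homodimerizes slowly and ethylene escapes.

Step 5
Reactants: 4 (R)-4-[(tert-butyldiphenylsilyl)oxy]butan-2-yl 3-oxobutanoate; 8 methyl (R,E)-5-[(tert-butyldimethylsilyl)oxy]hex-2-enoate
Product: 10 (R)-4-[(tert-butyldiphenylsilyl)oxy]butan-2-yl 6-[(R)-2-[(tert-butyldimethylsilyl)oxy]propyl]-2,4-dioxocyclohexane-1-carboxylate, via Michael adduct 9 (not isolated)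
Conditions: KOtBu (1.0 equiv), 4 (1.1 equiv), t-BuOH/THF, 0 °C; then 8, rt → 60 °C; 1 M HCl to pH 3, 0 °C
Reagents that add atoms: none
Why: The potassium enolate of 4 should add through its central carbon to the β-carbon of 8 (Michael addition, ring A bond C1–C6), and after proton transfer the enolate of the acetyl methyl group attacks the methyl ester with loss of methoxide (Claisen condensation of the Dieckmann type, bond C3–C4); the closest known reaction is the classical dihydroorsellinate synthesis from acetoacetates and crotonates. Ring A closes by a 6-exo-trig acyl substitution, and deprotonation of the product dione, the most acidic species present, pulls both reversible steps forward. The two new ring stereocentres (C1 and C6) form without control as a mixture that does not matter, since step 6 makes both carbons trigonal, while the two carbinol centres lie away from every acidic position and cannot epimerize. Chemoselectivity between the two esters is required and is built into the substrate: only the methyl ester can be reached through a six-membered ring, attack on the secondary ester would need a four-membered ring, and tert-butoxide does not transesterify. Forming the enolate of 4 first, with no excess base, keeps free alkoxide low, so γ-deprotonation of 8 with loss of silanolate should not compete with conjugate addition.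

Step 6
Reactants: 10 (R)-4-[(tert-butyldiphenylsilyl)oxy]butan-2-yl 6-[(R)-2-[(tert-butyldimethylsilyl)oxy]propyl]-2,4-dioxocyclohexane-1-carboxylate
Product: 13 (R)-4-[(tert-butyldiphenylsilyl)oxy]butan-2-yl 2,4-dihydroxy-6-[(R)-2-[(tert-butyldimethylsilyl)oxy]propyl]benzoate, via bis-silyl dienol ether 11 (not isolated), via bis-silyl aryl ether 12 (not isolated)
Conditions: TMSOTf (2.5 equiv), Et3N, CH2Cl2, 0 °C; pentane, filter; DDQ (1.1 equiv), PhMe, 0 °C → rt; K2CO3 (cat.), MeOH, 0 °C
Reagents that add atoms: none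
Why: Double O-silylation should turn the dione with its β-keto ester into a 1,3-bis(silyloxy)cyclohexa-1,3-diene, from which DDQ removes hydride and then a proton (quinone dehydrogenation of silyl enol ethers, driven here by aromatization), and methanolysis of the labile aryl silyl ethers frees the resorcylate without any acid that could strip the two alkyl silyl ethers.

Step 7
Reactants: 13 (R)-4-[(tert-butyldiphenylsilyl)oxy]butan-2-yl 2,4-dihydroxy-6-[(R)-2-[(tert-butyldimethylsilyl)oxy]propyl]benzoate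
Product: 14 (R)-4-[(tert-butyldiphenylsilyl)oxy]butan-2-yl 2,4-bis(benzyloxy)-6-[(R)-2-[(tert-butyldimethylsilyl)oxy]propyl]benzoate
Conditions: BnBr (2.5 equiv), K2CO3, n-Bu4NI (cat.), DMF, 50 °C
Reagents that add atoms: benzyl bromide, BrCc1ccccc1
Why: Williamson etherification of both phenoxides should proceed while the doubly ortho-substituted ester and the silyl ethers are inert to carbonate.

Step 8
Reactants: 14 (R)-4-[(tert-butyldiphenylsilyl)oxy]butan-2-yl 2,4-bis(benzyloxy)-6-[(R)-2-[(tert-butyldimethylsilyl)oxy]propyl]benzoate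
Product: 15 (R)-4-[(tert-butyldiphenylsilyl)oxy]butan-2-yl 2,4-bis(benzyloxy)-6-[(R)-2-hydroxypropyl]benzoate
Conditions: HF·pyridine, pyridine, THF, 0 °C → rt
Reagents that add atoms: none
Why: Buffered HF·pyridine should cleave the TBS ether well before the more robust TBDPS ether (selective fluoride desilylation), and the weakly acidic medium never generates the alkoxide that could attack the neighbouring ester.

Step 9
Reactants: 4 (R)-4-[(tert-butyldiphenylsilyl)oxy]butan-2-yl 3-oxobutanoate; 16 methyl (E)-but-2-enoate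
Product: 18 (R)-4-[(tert-butyldiphenylsilyl)oxy]butan-2-yl 6-methyl-2,4-dioxocyclohexane-1-carboxylate, via Michael adduct 17 (not isolated)
Conditions: KOtBu (1.0 equiv), 4 (1.1 equiv), t-BuOH/THF, 0 °C; then 16, rt → 60 °C; 1 M HCl to pH 3, 0 °C
Reagents that add atoms: none
Why: This is the parent case of the Michael–Claisen annulation of step 5 (acetoacetate plus crotonate to a dihydroorsellinate), with the same 6-exo-trig closure onto the only ester that can give a six-membered ring.

Step 10
Reactants: 18 (R)-4-[(tert-butyldiphenylsilyl)oxy]butan-2-yl 6-methyl-2,4-dioxocyclohexane-1-carboxylate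
Product: 21 (R)-4-[(tert-butyldiphenylsilyl)oxy]butan-2-yl 2,4-dihydroxy-6-methylbenzoate, via bis-silyl dienol ether 19 (not isolated), via bis-silyl aryl ether 20 (not isolated)
Conditions: TMSOTf (2.5 equiv), Et3N, CH2Cl2, 0 °C; pentane, filter; DDQ (1.1 equiv), PhMe, 0 °C → rt; K2CO3 (cat.), MeOH, 0 °C
Reagents that add atoms: none
Why: The same silylation and quinone dehydrogenation as in step 6 should aromatize the dione to the orsellinate ester.

Step 11
Reactants: 21 (R)-4-[(tert-butyldiphenylsilyl)oxy]butan-2-yl 2,4-dihydroxy-6-methylbenzoate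
Product: 22 (R)-4-[(tert-butyldiphenylsilyl)oxy]butan-2-yl 2,4-bis(benzyloxy)-6-methylbenzoate
Conditions: BnBr (2.5 equiv), K2CO3, n-Bu4NI (cat.), DMF, 50 °C
Reagents that add atoms: benzyl bromide, BrCc1ccccc1
Why: Williamson etherification of both phenols, as in step 7.

Step 12
Reactants: 23 methyl (R)-3-hydroxybutanoate
Product: 24 methyl (R)-3-(benzyloxy)butanoate
Conditions: BnOC(=NH)CCl3, TfOH (cat.), cyclohexane/CH2Cl2, rt
Reagents that add atoms: benzyl 2,2,2-trichloroacetimidate, N=C(OCc1ccccc1)C(Cl)(Cl)Cl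
Why: Acid-catalysed benzylation with the trichloroacetimidate avoids base, so the β-hydroxy ester should neither eliminate nor racemize.

Step 13
Reactants: 24 methyl (R)-3-(benzyloxy)butanoate
Product: 25 (R)-3-(benzyloxy)-N-methoxy-N-methylbutanamide
Conditions: MeNHOMe·HCl, i-PrMgCl, THF, −20 °C
Reagents that add atoms: N,O-dimethylhydroxylamine hydrochloride, CNOC.Cl
Why: The magnesium amide made from i-PrMgCl aminolyses the ester at low temperature (Weinreb amide synthesis), conditions under which a β-alkoxy ester should not eliminate.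

Step 14
Reactants: 22 (R)-4-[(tert-butyldiphenylsilyl)oxy]butan-2-yl 2,4-bis(benzyloxy)-6-methylbenzoate; 25 (R)-3-(benzyloxy)-N-methoxy-N-methylbutanamide
Product: 26 (R)-4-[(tert-butyldiphenylsilyl)oxy]butan-2-yl 2,4-bis(benzyloxy)-6-[(R)-4-(benzyloxy)-2-oxopentyl]benzoate
Conditions: LiN(i-Pr)2 (1.2 equiv), THF, −78 °C; then 25, −78 → −40 °C; aq. NH4Cl
Reagents that add atoms: none
Why: Lateral lithiation of the ortho-toluate gives an ester-stabilized benzylic anion whose acylation by the Weinreb amide stops at the chelated tetrahedral intermediate, so the benzyl ketone appears only on quench and cannot condense further with the ester.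

Step 15
Reactants: 26 (R)-4-[(tert-butyldiphenylsilyl)oxy]butan-2-yl 2,4-bis(benzyloxy)-6-[(R)-4-(benzyloxy)-2-oxopentyl]benzoate
Product: 27 (R)-4-hydroxybutan-2-yl 2,4-bis(benzyloxy)-6-[(R)-4-(benzyloxy)-2-oxopentyl]benzoate
Conditions: HF·pyridine, pyridine, THF, rt
Reagents that add atoms: none
Why: Fluoride desilylation under buffered, weakly acidic conditions should free the primary alcohol without the basic conditions that promote isocoumarin formation from the keto ester or acyl migration.

Step 16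
Reactants: 27 (R)-4-hydroxybutan-2-yl 2,4-bis(benzyloxy)-6-[(R)-4-(benzyloxy)-2-oxopentyl]benzoate
Product: 29 (R)-3-({2,4-bis(benzyloxy)-6-[(R)-4-(benzyloxy)-2-oxopentyl]benzoyl}oxy)butanoic acid, via aldehyde 28 (not isolated)
Conditions: TEMPO (cat.), PhI(OAc)2 (2.2 equiv), MeCN/H2O (1:1), rt
Reagents that add atoms: water, O
Why: Oxoammonium oxidation of the primary alcohol to the aldehyde and of its hydrate to the acid runs under mildly acidic conditions that should spare the benzyl ethers, the ketone and the β-aroyloxy group.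

Step 17
Reactants: 15 (R)-4-[(tert-butyldiphenylsilyl)oxy]butan-2-yl 2,4-bis(benzyloxy)-6-[(R)-2-hydroxypropyl]benzoate; 29 (R)-3-({2,4-bis(benzyloxy)-6-[(R)-4-(benzyloxy)-2-oxopentyl]benzoyl}oxy)butanoic acid
Product: 30 (R)-1-[3,5-bis(benzyloxy)-2-({[(R)-4-[(tert-butyldiphenylsilyl)oxy]butan-2-yl]oxy}carbonyl)phenyl]propan-2-yl (R)-3-({2,4-bis(benzyloxy)-6-[(R)-4-(benzyloxy)-2-oxopentyl]benzoyl}oxy)butanoate
Conditions: EDC·HCl, DMAP (cat.), CH2Cl2, 0 °C → rt
Reagents that add atoms: none
Why: Steglich esterification acylates the secondary alcohol at oxygen, so its configuration is retained, and catalytic DMAP at low temperature should keep β-elimination of the activated acid and attack of the alcohol on its neighbouring ester slow.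

Step 18
Reactants: 30 the silyl-protected coupled ester of step 17
Product: 31 (R)-1-[3,5-bis(benzyloxy)-2-({[(R)-4-hydroxybutan-2-yl]oxy}carbonyl)phenyl]propan-2-yl (R)-3-({2,4-bis(benzyloxy)-6-[(R)-4-(benzyloxy)-2-oxopentyl]benzoyl}oxy)butanoate
Conditions: HF·pyridine, pyridine, THF, rt
Reagents that add atoms: none
Why: Buffered fluoride desilylation should remove the TBDPS group without base, so the β-acyloxy ester and the β-benzyloxy ketone do not eliminate and the hindered benzoate does not migrate.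

Step 19
Reactants: 31 the primary alcohol of step 18
Product: 33 (R)-3-{[2,4-bis(benzyloxy)-6-((R)-2-{[(R)-3-({2,4-bis(benzyloxy)-6-[(R)-4-(benzyloxy)-2-oxopentyl]benzoyl}oxy)butanoyl]oxy}propyl)benzoyl]oxy}butanoic acid, via aldehyde 32 (not isolated)
Conditions: TEMPO (cat.), PhI(OAc)2 (2.2 equiv), MeCN/H2O (1:1), rt
Reagents that add atoms: water, O
Why: The same oxoammonium oxidation as in step 16 should take the primary alcohol through the aldehyde hydrate to the acid without touching esters, ketone or benzyl ethers.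

Step 20
Reactants: 33 the pentabenzyl acid of step 19
Product: 34 (R)-3-{[2,4-dihydroxy-6-((R)-2-{[(R)-3-({2,4-dihydroxy-6-[(R)-4-hydroxy-2-oxopentyl]benzoyl}oxy)butanoyl]oxy}propyl)benzoyl]oxy}butanoic acid
Conditions: H2 (1 atm), Pd/C, EtOAc/EtOH, rt
Reagents that add atoms: none
Why: Hydrogenolysis over Pd/C should cleave the four aryl benzyl ethers and the alkyl benzyl ether, while the esters, the ketone, the acid and the four stereocentres are inert.

**Compound list**
1 | (R)-butane-1,3-diol | C[C@@H](O)CCO | starting material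
2 | (R)-4-[(tert-butyldiphenylsilyl)oxy]butan-2-ol | C[C@@H](O)CCO[Si](c1ccccc1)(c1ccccc1)C(C)(C)C | intermediate
3 | diketene (4-methylideneoxetan-2-one) | C=C1CC(=O)O1 | starting material
4 | (R)-4-[(tert-butyldiphenylsilyl)oxy]butan-2-yl 3-oxobutanoate | CC(=O)CC(=O)O[C@H](C)CCO[Si](c1ccccc1)(c1ccccc1)C(C)(C)C | intermediate
5 | (R)-pent-4-en-2-ol | C[C@@H](O)CC=C | starting material
6 | (R)-tert-butyldimethyl(pent-4-en-2-yloxy)silane | C=CC[C@@H](C)O[Si](C)(C)C(C)(C)C | intermediate
7 | methyl acrylate | C=CC(=O)OC | starting material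
8 | methyl (R,E)-5-[(tert-butyldimethylsilyl)oxy]hex-2-enoate | COC(=O)/C=C/C[C@@H](C)O[Si](C)(C)C(C)(C)C | intermediate
9 | Michael adduct of 4 and 8 (not isolated): methyl 4-({[(R)-4-[(tert-butyldiphenylsilyl)oxy]butan-2-yl]oxy}carbonyl)-3-[(R)-2-[(tert-butyldimethylsilyl)oxy]propyl]-5-oxohexanoate, mixture at C3 and C4 | C[C@H](CC(CC(=O)OC)C(C(C)=O)C(=O)O[C@H](C)CCO[Si](c1ccccc1)(c1ccccc1)C(C)(C)C)O[Si](C)(C)C(C)(C)C | intermediate
10 | ring A dione: (R)-4-[(tert-butyldiphenylsilyl)oxy]butan-2-yl 6-[(R)-2-[(tert-butyldimethylsilyl)oxy]propyl]-2,4-dioxocyclohexane-1-carboxylate, mixture at ring C1 and C6 | C[C@H](CC1CC(=O)CC(=O)C1C(=O)O[C@H](C)CCO[Si](c1ccccc1)(c1ccccc1)C(C)(C)C)O[Si](C)(C)C(C)(C)C | intermediate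
11 | bis-silyl dienol ether of 10 (not isolated): the 2,4-bis[(trimethylsilyl)oxy]cyclohexa-1,3-diene-1-carboxylate | C[C@H](CC1CC(O[Si](C)(C)C)=CC(O[Si](C)(C)C)=C1C(=O)O[C@H](C)CCO[Si](c1ccccc1)(c1ccccc1)C(C)(C)C)O[Si](C)(C)C(C)(C)C | intermediate
12 | bis-silyl aryl ether (not isolated): the 2,4-bis[(trimethylsilyl)oxy]benzoate corresponding to 13 | C[C@H](Cc1cc(O[Si](C)(C)C)cc(O[Si](C)(C)C)c1C(=O)O[C@H](C)CCO[Si](c1ccccc1)(c1ccccc1)C(C)(C)C)O[Si](C)(C)C(C)(C)C | intermediate
13 | (R)-4-[(tert-butyldiphenylsilyl)oxy]butan-2-yl 2,4-dihydroxy-6-[(R)-2-[(tert-butyldimethylsilyl)oxy]propyl]benzoate | C[C@H](Cc1cc(O)cc(O)c1C(=O)O[C@H](C)CCO[Si](c1ccccc1)(c1ccccc1)C(C)(C)C)O[Si](C)(C)C(C)(C)C | intermediate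
14 | (R)-4-[(tert-butyldiphenylsilyl)oxy]butan-2-yl 2,4-bis(benzyloxy)-6-[(R)-2-[(tert-butyldimethylsilyl)oxy]propyl]benzoate | C[C@H](Cc1cc(OCc2ccccc2)cc(OCc2ccccc2)c1C(=O)O[C@H](C)CCO[Si](c1ccccc1)(c1ccccc1)C(C)(C)C)O[Si](C)(C)C(C)(C)C | intermediate
15 | (R)-4-[(tert-butyldiphenylsilyl)oxy]butan-2-yl 2,4-bis(benzyloxy)-6-[(R)-2-hydroxypropyl]benzoate | C[C@H](Cc1cc(OCc2ccccc2)cc(OCc2ccccc2)c1C(=O)O[C@H](C)CCO[Si](c1ccccc1)(c1ccccc1)C(C)(C)C)O | intermediate
16 | methyl (E)-but-2-enoate | C/C=C/C(=O)OC | starting material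
17 | Michael adduct of 4 and 16 (not isolated): methyl 4-({[(R)-4-[(tert-butyldiphenylsilyl)oxy]butan-2-yl]oxy}carbonyl)-3-methyl-5-oxohexanoate, mixture at C3 and C4 | C[C@H](CCO[Si](c1ccccc1)(c1ccccc1)C(C)(C)C)OC(=O)C(C(C)=O)C(C)CC(=O)OC | intermediate
18 | ring B dione: (R)-4-[(tert-butyldiphenylsilyl)oxy]butan-2-yl 6-methyl-2,4-dioxocyclohexane-1-carboxylate, mixture at ring C1 and C6 | C[C@H](CCO[Si](c1ccccc1)(c1ccccc1)C(C)(C)C)OC(=O)C1C(=O)CC(=O)CC1C | intermediate
19 | bis-silyl dienol ether of 18 (not isolated): the 6-methyl-2,4-bis[(trimethylsilyl)oxy]cyclohexa-1,3-diene-1-carboxylate | C[C@H](CCO[Si](c1ccccc1)(c1ccccc1)C(C)(C)C)OC(=O)C1=C(O[Si](C)(C)C)C=C(O[Si](C)(C)C)CC1C | intermediate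
20 | bis-silyl aryl ether (not isolated): the 6-methyl-2,4-bis[(trimethylsilyl)oxy]benzoate corresponding to 21 | C[C@H](CCO[Si](c1ccccc1)(c1ccccc1)C(C)(C)C)OC(=O)c1c(O[Si](C)(C)C)cc(O[Si](C)(C)C)cc1C | intermediate
21 | (R)-4-[(tert-butyldiphenylsilyl)oxy]butan-2-yl 2,4-dihydroxy-6-methylbenzoate | C[C@H](CCO[Si](c1ccccc1)(c1ccccc1)C(C)(C)C)OC(=O)c1c(O)cc(O)cc1C | intermediate
22 | (R)-4-[(tert-butyldiphenylsilyl)oxy]butan-2-yl 2,4-bis(benzyloxy)-6-methylbenzoate | C[C@H](CCO[Si](c1ccccc1)(c1ccccc1)C(C)(C)C)OC(=O)c1c(OCc2ccccc2)cc(OCc2ccccc2)cc1C | intermediate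
23 | methyl (R)-3-hydroxybutanoate | COC(=O)C[C@@H](C)O | starting material
24 | methyl (R)-3-(benzyloxy)butanoate | COC(=O)C[C@@H](C)OCc1ccccc1 | intermediate
25 | (R)-3-(benzyloxy)-N-methoxy-N-methylbutanamide | CON(C)C(=O)C[C@@H](C)OCc1ccccc1 | intermediate
26 | (R)-4-[(tert-butyldiphenylsilyl)oxy]butan-2-yl 2,4-bis(benzyloxy)-6-[(R)-4-(benzyloxy)-2-oxopentyl]benzoate | C[C@H](CCO[Si](c1ccccc1)(c1ccccc1)C(C)(C)C)OC(=O)c1c(OCc2ccccc2)cc(OCc2ccccc2)cc1CC(=O)C[C@@H](C)OCc1ccccc1 | intermediate
27 | (R)-4-hydroxybutan-2-yl 2,4-bis(benzyloxy)-6-[(R)-4-(benzyloxy)-2-oxopentyl]benzoate | C[C@H](CCO)OC(=O)c1c(OCc2ccccc2)cc(OCc2ccccc2)cc1CC(=O)C[C@@H](C)OCc1ccccc1 | intermediate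
28 | (R)-4-oxobutan-2-yl 2,4-bis(benzyloxy)-6-[(R)-4-(benzyloxy)-2-oxopentyl]benzoate (aldehyde, not isolated) | C[C@H](CC=O)OC(=O)c1c(OCc2ccccc2)cc(OCc2ccccc2)cc1CC(=O)C[C@@H](C)OCc1ccccc1 | intermediate
29 | ring B acid: (R)-3-({2,4-bis(benzyloxy)-6-[(R)-4-(benzyloxy)-2-oxopentyl]benzoyl}oxy)butanoic acid | C[C@H](CC(=O)O)OC(=O)c1c(OCc2ccccc2)cc(OCc2ccccc2)cc1CC(=O)C[C@@H](C)OCc1ccccc1 | intermediate
30 | coupled ester: (R)-1-[3,5-bis(benzyloxy)-2-({[(R)-4-[(tert-butyldiphenylsilyl)oxy]butan-2-yl]oxy}carbonyl)phenyl]propan-2-yl (R)-3-({2,4-bis(benzyloxy)-6-[(R)-4-(benzyloxy)-2-oxopentyl]benzoyl}oxy)butanoate | C[C@H](Cc1cc(OCc2ccccc2)cc(OCc2ccccc2)c1C(=O)O[C@H](C)CCO[Si](c1ccccc1)(c1ccccc1)C(C)(C)C)OC(=O)C[C@@H](C)OC(=O)c1c(OCc2ccccc2)cc(OCc2ccccc2)cc1CC(=O)C[C@@H](C)OCc1ccccc1 | intermediate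
31 | primary alcohol: as 30 with the (R)-4-hydroxybutan-2-yl ester on ring A | C[C@H](Cc1cc(OCc2ccccc2)cc(OCc2ccccc2)c1C(=O)O[C@H](C)CCO)OC(=O)C[C@@H](C)OC(=O)c1c(OCc2ccccc2)cc(OCc2ccccc2)cc1CC(=O)C[C@@H](C)OCc1ccccc1 | intermediate
32 | aldehyde (not isolated): as 30 with the (R)-4-oxobutan-2-yl ester on ring A | C[C@H](Cc1cc(OCc2ccccc2)cc(OCc2ccccc2)c1C(=O)O[C@H](C)CC=O)OC(=O)C[C@@H](C)OC(=O)c1c(OCc2ccccc2)cc(OCc2ccccc2)cc1CC(=O)C[C@@H](C)OCc1ccccc1 | intermediate
33 | pentabenzyl acid: (R)-3-{[2,4-bis(benzyloxy)-6-((R)-2-{[(R)-3-({2,4-bis(benzyloxy)-6-[(R)-4-(benzyloxy)-2-oxopentyl]benzoyl}oxy)butanoyl]oxy}propyl)benzoyl]oxy}butanoic acid | C[C@H](Cc1cc(OCc2ccccc2)cc(OCc2ccccc2)c1C(=O)O[C@H](C)CC(=O)O)OC(=O)C[C@@H](C)OC(=O)c1c(OCc2ccccc2)cc(OCc2ccccc2)cc1CC(=O)C[C@@H](C)OCc1ccccc1 | intermediate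
34 | the target hansforester: (R)-3-{[2,4-dihydroxy-6-((R)-2-{[(R)-3-({2,4-dihydroxy-6-[(R)-4-hydroxy-2-oxopentyl]benzoyl}oxy)butanoyl]oxy}propyl)benzoyl]oxy}butanoic acid | C[C@H](Cc1cc(O)cc(O)c1C(=O)O[C@H](C)CC(=O)O)OC(=O)C[C@@H](C)OC(=O)c1c(O)cc(O)cc1CC(=O)C[C@@H](C)O | target

**Count**
Total: 20 steps. Longest linear sequence: 12 steps (steps 1, 2, 9, 10, 11, 14, 15, 16, 17, 18, 19, 20, from (R)-butane-1,3-diol).

**Steps most likely to fail**

Step 5. The enoate may be deprotonated at its γ-position and lose silanolate to give a dienoate, or the Michael addition may revert before the Claisen closure, so that the annulation stalls. The fallback takes ring A from the crotonate series and installs the side chain afterwards. Setting out from 22, lateral lithiation (LiN(i-Pr)2, THF, −78 °C) and acylation with N-methoxy-N-methylacetamide should give the methyl ketone (R)-4-[(tert-butyldiphenylsilyl)oxy]butan-2-yl 2,4-bis(benzyloxy)-6-(2-oxopropyl)benzoate F1. Enantioselective reduction of this benzyl methyl ketone with an (R)-selective alcohol dehydrogenase (enzyme from Lactobacillus kefir, NADP+, propan-2-ol, buffer) would then set the side-chain carbinol by reagent control and rejoin the route at 15.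

Step 6. Double silylation may stay incomplete, the electron-rich dienol ether may add to the quinone instead of transferring hydride, or oxidation may continue at the new benzylic position. The fallback introduces the unsaturation through selenium. Setting out from 10, double deprotonation (LiN(i-Pr)2, 2.2 equiv, THF, −78 °C) and trapping with PhSeBr should selenenylate the ester-bearing ring carbon to give (R)-4-[(tert-butyldiphenylsilyl)oxy]butan-2-yl 6-[(R)-2-[(tert-butyldimethylsilyl)oxy]propyl]-2,4-dioxo-1-(phenylselanyl)cyclohexane-1-carboxylate F2. Oxidation with H2O2 (CH2Cl2/pyridine, 0 °C), syn-elimination of the selenoxide toward the neighbouring ring CH and enolization would rejoin the route at 13.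

Step 17. The freed side-chain hydroxyl may attack the neighbouring benzoate under the basic acylation catalyst (lactonization to a dihydroisocoumarin with loss of the butanediol unit), and the activated acid may lose its β-aroyloxy group by elimination. The fallback never liberates the alcohol. Setting out from 29, 1-chloro-N,N,2-trimethylprop-1-en-1-amine in CH2Cl2 should give under neutral conditions the acid chloride (R)-3-({2,4-bis(benzyloxy)-6-[(R)-4-(benzyloxy)-2-oxopentyl]benzoyl}oxy)butanoyl chloride F3. This would acylate the silyl ether 14 directly with ZnCl2 (cat.) in CH2Cl2 (acylative cleavage of a TBS ether by an acid chloride), rejoining the route at 30 and making step 8 unnecessary.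

Further compounds
F1 | step 5 | (R)-4-[(tert-butyldiphenylsilyl)oxy]butan-2-yl 2,4-bis(benzyloxy)-6-(2-oxopropyl)benzoate | C[C@H](CCO[Si](c1ccccc1)(c1ccccc1)C(C)(C)C)OC(=O)c1c(OCc2ccccc2)cc(OCc2ccccc2)cc1CC(C)=O
F2 | step 6 | (R)-4-[(tert-butyldiphenylsilyl)oxy]butan-2-yl 6-[(R)-2-[(tert-butyldimethylsilyl)oxy]propyl]-2,4-dioxo-1-(phenylselanyl)cyclohexane-1-carboxylate | C[C@H](CC1CC(=O)CC(=O)C1([Se]c1ccccc1)C(=O)O[C@H](C)CCO[Si](c1ccccc1)(c1ccccc1)C(C)(C)C)O[Si](C)(C)C(C)(C)C
F3 | step 17 | (R)-3-({2,4-bis(benzyloxy)-6-[(R)-4-(benzyloxy)-2-oxopentyl]benzoyl}oxy)butanoyl chloride | ClC(=O)C[C@@H](C)OC(=O)c1c(OCc2ccccc2)cc(OCc2ccccc2)cc1CC(=O)C[C@@H](C)OCc1ccccc1
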